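**Retrosynthetic overview**
1. The target is a 1,2-diacyl-sn-glycerol with two identical C18 acyl chains (chain atoms numbered from the carboxyl carbon C1). The O3 protecting group and both ester C–O bonds are cut, giving 3-O-(4-methoxybenzyl)-sn-glycerol (from (S)-solketal) and two equivalents of one epoxy dienediynoic acid.
2. The acid is cut at C5–C6 of the diyne (Cadiot–Chodkiewicz) into 5-bromopent-4-ynoic acid and an ethynyl oxirane. The ethynyl carbon C7 goes back through an aldehyde (Ohira–Bestmann) to a CH2OH group.
3. Feature carrying the strategy: the trans-oxirane C8–C9 has C7 directly beside it. With C7 as CH2OH, C8=C9 is an E-allylic alcohol and the only alkene with a hydroxyl handle, while the Z,Z-diene C13–C16 has none. A Ti/tartrate epoxidation therefore builds the oxirane and both stereocentres C8 and C9.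
4. The trienol comes from hex-5-yn-1-ol and but-1-yne: bromoalkyne coupling, zinc cis-reduction of the diyne, oxidation, Horner–Wadsworth–Emmons olefination, DIBAL reduction.
5. Ring order: the oxirane is the only ring made. It is closed once (step 7), before any fragment coupling, and enters the target twice through acid 14; the dioxolane of solketal is only a protecting ring.

Key step: step 7

Remark on the chemistry: the glycerol stereocentre of the target is (S), i.e. a 1,2-diacyl-sn-glycerol with free O3, and both acyl groups are the same (8S,9S) acid, so one acid serves both positions and (S)-solketal supplies the glycerol.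

**Step 1**
Reactants: 1 hex-5-yn-1-ol
Product: 2 6-bromohex-5-yn-1-ol
Conditions: NBS, AgNO3 (cat.), acetone, rt, dark
Reagents that add atoms: N-bromosuccinimide, O=C1CCC(=O)N1Br
Why: Silver-catalysed electrophilic bromination of a terminal alkyne (the silver acetylide is brominated by NBS) is selective for the C(sp)–H bond and should leave the primary alcohol untouched.

**Step 2**
Reactants: 2 6-bromohex-5-yn-1-ol; 3 but-1-yne (excess, condensed in)
Product: 4 deca-5,7-diyn-1-ol
Conditions: CuCl (cat.), NH2OH·HCl, 30% aq. n-BuNH2, MeOH, 0 °C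
Reagents that add atoms: none
Why: Cadiot–Chodkiewicz coupling, in which the monovalent copper acetylide of but-1-yne substitutes the bromoalkyne to give the unsymmetrical 1,3-diyne, the cheap volatile alkyne in excess suppressing homocoupling of 2.

**Step 3**
Reactants: 4 deca-5,7-diyn-1-ol
Product: 5 (5Z,7Z)-deca-5,7-dien-1-ol
Conditions: Zn dust activated with Cu(OAc)2 and AgNO3, MeOH/H2O 1:1, 40 °C, dark
Reagents that add atoms: none
Why: Boland-type zinc reduction, in which conjugated triple bonds take up two electrons and two protons on the metal surface with cis delivery of hydrogen, should convert the diyne into the 5Z,7Z-diene and stop there because non-conjugated alkenes are inert to the couple.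

**Step 4**
Reactants: 5 (5Z,7Z)-deca-5,7-dien-1-ol
Product: 6 (5Z,7Z)-deca-5,7-dienal
Conditions: Dess–Martin periodinane, NaHCO3, CH2Cl2, 0 °C to rt
Reagents that add atoms: none
Why: Dess–Martin oxidation of a primary alcohol stops at the aldehyde under buffered, non-acidic conditions that should not isomerise the Z,Z-diene.

**Step 5**
Reactants: 6 (5Z,7Z)-deca-5,7-dienal
Product: 7 ethyl (2E,7Z,9Z)-dodeca-2,7,9-trienoate
Conditions: (EtO)2P(O)CH2CO2Et, NaH, THF, 0 °C
Reagents that add atoms: triethyl phosphonoacetate, CCOC(=O)CP(=O)(OCC)OCC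
Why: Horner–Wadsworth–Emmons olefination with a stabilised phosphonate anion gives the E-enoate through reversible addition and preferential collapse of the anti adduct, which sets the C2=C3 geometry.

**Step 6**
Reactants: 7 ethyl (2E,7Z,9Z)-dodeca-2,7,9-trienoate
Product: 8 (2E,7Z,9Z)-dodeca-2,7,9-trien-1-ol
Conditions: i-Bu2AlH (2.5 equiv), CH2Cl2, −78 °C; aq. Rochelle salt
Reagents that add atoms: none
Why: 1,2-Reduction of an α,β-unsaturated ester by two hydride transfers from i-Bu2AlH at low temperature gives the E-allylic alcohol without touching the remote diene.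

**Step 7**
Reactants: 8 (2E,7Z,9Z)-dodeca-2,7,9-trien-1-ol
Product: 9 [(2S,3S)-3-[(4Z,6Z)-nona-4,6-dien-1-yl]oxiran-2-yl]methanol
Conditions: Ti(OiPr)4 (10 mol%), L-(+)-diethyl tartrate (12 mol%), t-BuOOH (anhydrous, 2 equiv), 4 Å MS, CH2Cl2, −20 °C
Reagents that add atoms: tert-butyl hydroperoxide, CC(C)(C)OO
Why: Ligand exchange places the alkoxide of 8, the tartrate and the tert-butyl peroxide on one tetravalent titanium centre of the dimeric Ti–tartrate complex, and the distal peroxide oxygen is then passed to C2=C3 through a concerted spiro transition state. The closest known reaction type is the catalytic Sharpless asymmetric epoxidation of E-2-alken-1-ols. The oxirane (C2, C3, O) is closed by this single [2+1] oxygen-atom transfer, which forms both C–O bonds at once, so the E geometry is carried over as the trans ring. C2 and C3 are both set by the L-(+)-tartrate ligand, which delivers oxygen to the lower face of the alkene when the allylic alcohol is drawn in the plane with CH2OH at the lower right, giving (2S,3S). The step needs site selectivity over the more electron-rich 7Z,9Z-diene as well as enantioface selectivity. Both come from the C1 hydroxyl, which ties only C2=C3 to the chiral titanium peroxide, while the unbound diene should not be oxidised by this reagent at −20 °C.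

**Step 8**
Reactants: 9 [(2S,3S)-3-[(4Z,6Z)-nona-4,6-dien-1-yl]oxiran-2-yl]methanol
Product: 10 (2R,3S)-3-[(4Z,6Z)-nona-4,6-dien-1-yl]oxirane-2-carbaldehyde
Conditions: Dess–Martin periodinane, NaHCO3, CH2Cl2, 0 °C; filtered through a short silica pad and used at once
Reagents that add atoms: none
Why: Dess–Martin oxidation of a 2,3-epoxy alcohol to the epoxy aldehyde under buffered conditions; the ring carbon next to the carbonyl resists enolisation because of ring strain, so no epimerisation is expected (the descriptor at C2 changes to R only through the priority rules).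

**Step 9**
Reactants: 10 (2R,3S)-3-[(4Z,6Z)-nona-4,6-dien-1-yl]oxirane-2-carbaldehyde
Product: 11 (2S,3S)-2-ethynyl-3-[(4Z,6Z)-nona-4,6-dien-1-yl]oxirane
Conditions: dimethyl (1-diazo-2-oxopropyl)phosphonate, K2CO3, MeOH, 0 °C to rt
Reagents that add atoms: dimethyl (1-diazo-2-oxopropyl)phosphonate, CC(=O)C(=[N+]=[N-])P(=O)(OC)OC
Why: Seyferth–Gilbert homologation in the Ohira–Bestmann variant, in which the diazomethylphosphonate anion freed by methanolysis adds to the aldehyde, dimethyl phosphate is eliminated and loss of N2 with a 1,2-hydrogen shift gives the terminal alkyne, the mild carbonate base leaving the oxirane and its stereocentres intact.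

**Step 10**
Reactants: 12 pent-4-ynoic acid
Product: 13 5-bromopent-4-ynoic acid
Conditions: Br2, KOH, H2O, 0 °C to rt; then cold dil. HCl to pH 2
Reagents that add atoms: bromine, BrBr
Why: Hypobromite bromination of a terminal alkyne in aqueous base brominates the acetylide while the carboxylate stays inert, and it avoids silver salts, which could cycloisomerise a pent-4-ynoic acid to the enol lactone.

**Step 11**
Reactants: 11 (2S,3S)-2-ethynyl-3-[(4Z,6Z)-nona-4,6-dien-1-yl]oxirane; 13 5-bromopent-4-ynoic acid (1.3 equiv, added slowly)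
Product: 14 7-[(2S,3S)-3-[(4Z,6Z)-nona-4,6-dien-1-yl]oxiran-2-yl]hepta-4,6-diynoic acid
Conditions: CuCl (cat.), NH2OH·HCl, 30% aq. n-BuNH2, MeOH, 0 °C; cold aq. citric acid to pH 4, EtOAc
Reagents that add atoms: none
Why: Cadiot–Chodkiewicz coupling of the monovalent copper acetylide of 11 with the bromoalkynoate forms the C5–C6 bond of the diyne; the oxirane carbons are not involved and primary amines should not open the epoxide at 0 °C on this time scale, so both stereocentres are carried through.

**Step 12**
Reactants: 15 (S)-solketal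
Product: 16 (S)-4-{[(4-methoxybenzyl)oxy]methyl}-2,2-dimethyl-1,3-dioxolane
Conditions: NaH, 4-methoxybenzyl chloride, n-Bu4NI (cat.), DMF, 0 °C to rt
Reagents that add atoms: 4-methoxybenzyl chloride, COc1ccc(CCl)cc1
Why: Williamson ether synthesis, the sodium alkoxide displacing the benzylic chloride by SN2 under iodide catalysis without touching the stereocentre.

**Step 13**
Reactants: 16 (S)-4-{[(4-methoxybenzyl)oxy]methyl}-2,2-dimethyl-1,3-dioxolane
Product: 17 (R)-3-[(4-methoxybenzyl)oxy]propane-1,2-diol (3-O-(4-methoxybenzyl)-sn-glycerol)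
Conditions: AcOH/H2O 4:1, 40 °C
Reagents that add atoms: none
Why: Acid-catalysed hydrolysis of the isopropylidene acetal in aqueous acetic acid, which a 4-methoxybenzyl ether tolerates, frees the 1,2-diol without affecting the stereocentre (the descriptor changes to R only through the priority rules).

**Step 14**
Reactants: 17 (R)-3-[(4-methoxybenzyl)oxy]propane-1,2-diol; 14 7-[(2S,3S)-3-[(4Z,6Z)-nona-4,6-dien-1-yl]oxiran-2-yl]hepta-4,6-diynoic acid (2.4 equiv)
Product: 18 (2S)-3-[(4-methoxybenzyl)oxy]propane-1,2-diyl bis{7-[(2S,3S)-3-[(4Z,6Z)-nona-4,6-dien-1-yl]oxiran-2-yl]hepta-4,6-diynoate}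
Conditions: DCC, DMAP, CH2Cl2, 0 °C to rt, dark, argon
Reagents that add atoms: none
Why: Steglich esterification, in which DCC activates the acid as the O-acylisourea and DMAP relays the acyl group to the primary and the secondary hydroxyl; acylation occurs at oxygen only, so the glycerol stereocentre and the oxiranes are unchanged.

**Step 15**
Reactants: 18 (2S)-3-[(4-methoxybenzyl)oxy]propane-1,2-diyl bis{7-[(2S,3S)-3-[(4Z,6Z)-nona-4,6-dien-1-yl]oxiran-2-yl]hepta-4,6-diynoate}
Product: 19 (2S)-3-hydroxypropane-1,2-diyl bis{7-[(2S,3S)-3-[(4Z,6Z)-nona-4,6-dien-1-yl]oxiran-2-yl]hepta-4,6-diynoate} (target)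
Conditions: DDQ (1.5 equiv), CH2Cl2/pH 7 phosphate buffer 10:1, 0 °C; rapid chromatography on boric-acid-treated silica, cold
Reagents that add atoms: none
Why: Oxidative cleavage of the 4-methoxybenzyl ether by DDQ (hydride abstraction to the oxocarbenium ion, then hydrolysis) under buffered two-phase conditions at 0 °C, which should be neutral enough to avoid acyl migration from O2 to O3 and opening of the oxiranes.

**Compound list**
1 | hex-5-yn-1-ol | OCCCCC#C | starting material
2 | 6-bromohex-5-yn-1-ol | OCCCCC#CBr | intermediate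
3 | but-1-yne | CCC#C | starting material
4 | deca-5,7-diyn-1-ol | OCCCCC#CC#CCC | intermediate
5 | (5Z,7Z)-deca-5,7-dien-1-ol | OCCCC/C=C\C=C/CC | intermediate
6 | (5Z,7Z)-deca-5,7-dienal | O=CCCC/C=C\C=C/CC | intermediate
7 | ethyl (2E,7Z,9Z)-dodeca-2,7,9-trienoate | CCOC(=O)/C=C/CCC/C=C\C=C/CC | intermediate
8 | (2E,7Z,9Z)-dodeca-2,7,9-trien-1-ol | OC/C=C/CCC/C=C\C=C/CC | intermediate
9 | [(2S,3S)-3-[(4Z,6Z)-nona-4,6-dien-1-yl]oxiran-2-yl]methanol | OC[C@@H]1O[C@H]1CCC/C=C\C=C/CC | intermediate
10 | (2R,3S)-3-[(4Z,6Z)-nona-4,6-dien-1-yl]oxirane-2-carbaldehyde | O=C[C@@H]1O[C@H]1CCC/C=C\C=C/CC | intermediate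
11 | (2S,3S)-2-ethynyl-3-[(4Z,6Z)-nona-4,6-dien-1-yl]oxirane | C#C[C@@H]1O[C@H]1CCC/C=C\C=C/CC | intermediate
12 | pent-4-ynoic acid | C#CCCC(=O)O | starting material
13 | 5-bromopent-4-ynoic acid | BrC#CCCC(=O)O | intermediate
14 | 7-[(2S,3S)-3-[(4Z,6Z)-nona-4,6-dien-1-yl]oxiran-2-yl]hepta-4,6-diynoic acid | OC(=O)CCC#CC#C[C@@H]1O[C@H]1CCC/C=C\C=C/CC | intermediate
15 | (S)-solketal | CC1(C)OC[C@H](CO)O1 | starting material
16 | (S)-4-{[(4-methoxybenzyl)oxy]methyl}-2,2-dimethyl-1,3-dioxolane | CC1(C)OC[C@H](COCc2ccc(OC)cc2)O1 | intermediate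
17 | (R)-3-[(4-methoxybenzyl)oxy]propane-1,2-diol | OC[C@H](COCc1ccc(OC)cc1)O | intermediate
18 | (2S)-3-[(4-methoxybenzyl)oxy]propane-1,2-diyl bis{7-[(2S,3S)-3-[(4Z,6Z)-nona-4,6-dien-1-yl]oxiran-2-yl]hepta-4,6-diynoate} | CC/C=C\C=C/CCC[C@@H]1O[C@H]1C#CC#CCCC(=O)OC[C@H](COCc2ccc(OC)cc2)OC(=O)CCC#CC#C[C@@H]1O[C@H]1CCC/C=C\C=C/CC | intermediate
19 | (2S)-3-hydroxypropane-1,2-diyl bis{7-[(2S,3S)-3-[(4Z,6Z)-nona-4,6-dien-1-yl]oxiran-2-yl]hepta-4,6-diynoate} | CC/C=C\C=C/CCC[C@@H]1O[C@H]1C#CC#CCCC(=O)OC[C@H](CO)OC(=O)CCC#CC#C[C@@H]1O[C@H]1CCC/C=C\C=C/CC | target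

**Step count**
Total steps: 15
Longest linear sequence: 12 steps (steps 1–9, 11, 14, 15)

**Steps most likely to fail**

Step 15. The risk is migration of the acyl group from O2 to the freed O3 during or after the deprotection, together with oxidative damage to the Z,Z-dienes by DDQ. The fallback swaps the oxidatively cleaved ether for a silyl ether removed by buffered fluoride. It sets out from 15, which is silylated (t-BuPh2SiCl, imidazole, DMF) to (R)-tert-butyl[(2,2-dimethyl-1,3-dioxolan-4-yl)methoxy]diphenylsilane F1. The acetal is hydrolysed (AcOH/H2O, 40 °C) to (R)-3-[(tert-butyldiphenylsilyl)oxy]propane-1,2-diol F2, which is acylated with 14 (DCC, DMAP, CH2Cl2) to the silyl-protected diester F3. Desilylation with n-Bu4NF buffered with AcOH (THF, 0 °C) needs no oxidant and should be close to neutral; the fallback comes back to the route at 19.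

Step 11. The risk is loss of the free epoxy diynoic acid through decomposition on acidification and concentration, and consumption of the bromo acid by homocoupling. The fallback moves the coupling onto the glycerol ester so that no free epoxy acid is handled. It sets out from 11 (with 13 and 17): 17 is acylated with 13 (DCC, DMAP, CH2Cl2) to (2S)-3-[(4-methoxybenzyl)oxy]propane-1,2-diyl bis(5-bromopent-4-ynoate) F4. A twofold Cadiot–Chodkiewicz coupling of F4 with 11 (2.5 equiv; CuCl, NH2OH·HCl, n-BuNH2, MeOH/THF, 0 °C, short reaction time) then gives the protected diester directly; the fallback comes back to the route at 18, and step 14 is no longer needed.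

Step 3. The risk is that the double reduction stalls at the enyne, or over-reduces and partly isomerises to E alkenes, giving isomer mixtures that are hard to separate. The fallback fixes one Z alkene before the carbon–carbon coupling, so only one triple bond, in an enyne, has to be reduced. It sets out from 2, which is reduced with diimide (2-nitrobenzenesulfonyl hydrazide, Et3N, THF/i-PrOH) to (Z)-6-bromohex-5-en-1-ol F5. Sonogashira coupling of F5 with 3 (Pd(PPh3)4, CuI, n-BuNH2, THF, rt) gives (Z)-dec-5-en-7-yn-1-ol F6 with retention of geometry. The single triple bond of F6 is then cis-reduced, either with the zinc couple of step 3 or with H2 over Pd on CaCO3 poisoned with Pb(OAc)2 and quinoline; the fallback comes back to the route at 5.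

**Further compounds**
F1 | step 15 | (R)-tert-butyl[(2,2-dimethyl-1,3-dioxolan-4-yl)methoxy]diphenylsilane | CC1(C)OC[C@H](CO[Si](c2ccccc2)(c2ccccc2)C(C)(C)C)O1
F2 | step 15 | (R)-3-[(tert-butyldiphenylsilyl)oxy]propane-1,2-diol | OC[C@H](CO[Si](c1ccccc1)(c1ccccc1)C(C)(C)C)O
F3 | step 15 | (2R)-3-[(tert-butyldiphenylsilyl)oxy]propane-1,2-diyl bis{7-[(2S,3S)-3-[(4Z,6Z)-nona-4,6-dien-1-yl]oxiran-2-yl]hepta-4,6-diynoate} | CC/C=C\C=C/CCC[C@@H]1O[C@H]1C#CC#CCCC(=O)OC[C@H](CO[Si](c2ccccc2)(c2ccccc2)C(C)(C)C)OC(=O)CCC#CC#C[C@@H]1O[C@H]1CCC/C=C\C=C/CC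
F4 | step 11 | (2S)-3-[(4-methoxybenzyl)oxy]propane-1,2-diyl bis(5-bromopent-4-ynoate) | BrC#CCCC(=O)OC[C@H](COCc1ccc(OC)cc1)OC(=O)CCC#CBr
F5 | step 3 | (Z)-6-bromohex-5-en-1-ol | OCCCC/C=C\Br
F6 | step 3 | (Z)-dec-5-en-7-yn-1-ol | OCCCC/C=C\C#CCC
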